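Both flavan units are cut back to one protected monomer and joined last by a cation–arene coupling between C4 of the upper unit and C6 of the lower one. The route rests on making that monomer's pyran ring (O1–C2–C3–C4–C4a–C8a; ring F of the lower unit, whose benzo and catechol rings are D and E) by ring expansion: an enantiopure 2-(α-hydroxybenzyl)-2,3-dihydrobenzofuran undergoes an acid-triggered 1,2-oxygen shift. The step exploits C2 being benzylic to electron-rich ring E and vicinal to the C3 oxygen: ionisation, participation by the furan oxygen and acetate capture enlarge the five-membered ether to the chroman, install the C3 acetate and set 2,3-trans in one operation.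

Key step: step 5

Remark on the chemistry: the target is read as upper unit 2R,3S,4R (2α-aryl, 3β-OH, 4α-aryl, all-trans) and lower unit 2R,3S. In the O-benzylated dimers the same 4α geometry carries the CIP label S, because the benzyl ethers change the ranking at C4. The enantiomer of the fructose-derived epoxidation ketone (made from L-sorbose) is taken as a purchasable catalyst.

Step 1
Reactants: 1 1-[4-(benzyloxy)-2-hydroxyphenyl]ethan-1-one; 2 3,4-bis(benzyloxy)benzaldehyde
Product: 3 (2E)-1-[4-(benzyloxy)-2-hydroxyphenyl]-3-[3,4-bis(benzyloxy)phenyl]prop-2-en-1-one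
Conditions: KOH (aq.), EtOH, 25 °C
Reagents that add atoms: none
Why: Claisen–Schmidt condensation, in which the acetophenone enolate adds to the non-enolisable aldehyde and dehydration should give the conjugated (E)-enone with the chelated 2'-OH left free.

Step 2
Reactants: 3 (2E)-1-[4-(benzyloxy)-2-hydroxyphenyl]-3-[3,4-bis(benzyloxy)phenyl]prop-2-en-1-one
Product: 5 5-(benzyloxy)-2-{(2E)-3-[3,4-bis(benzyloxy)phenyl]prop-2-en-1-yl}phenol, via chalcone ethyl carbonate 4 (not isolated)
Conditions: ClCO2Et, Et3N, THF, 0 °C; then NaBH4, THF/H2O, 0 → 25 °C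
Reagents that add atoms: ethyl chloroformate CCOC(Cl)=O (its atoms are carried only in 4 and are lost again before 5)
Why: Reductive deoxygenation of a 2'-hydroxychalcone to a 2-cinnamylphenol, in which ketone reduction, carbonate transfer and loss to an ortho-quinone methide, and 1,4-hydride addition should leave the (E)-styrenyl alkene in place.

Step 3
Reactants: 5 5-(benzyloxy)-2-{(2E)-3-[3,4-bis(benzyloxy)phenyl]prop-2-en-1-yl}phenol
Product: 6 {5-(benzyloxy)-2-[(2E)-3-[3,4-bis(benzyloxy)phenyl]prop-2-en-1-yl]phenoxy}tri(propan-2-yl)silane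
Conditions: iPr3SiCl, imidazole, DMF, 25 °C
Reagents that add atoms: triisopropylsilyl chloride CC(C)[Si](Cl)(C(C)C)C(C)C
Why: Silyl ether formation masks the oxidation-prone phenol for the epoxidation, and the bulky silyl group should resist the pH 10.5 medium of step 4.

Step 4
Reactants: 6 {5-(benzyloxy)-2-[(2E)-3-[3,4-bis(benzyloxy)phenyl]prop-2-en-1-yl]phenoxy}tri(propan-2-yl)silane
Product: 8 (S)-[3,4-bis(benzyloxy)phenyl][(2R)-6-(benzyloxy)-2,3-dihydro-1-benzofuran-2-yl]methanol, via silylated (2S,3S)-epoxide 7 (not isolated)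
Conditions: ent-Shi ketone (30 mol %), KHSO5 (Oxone), K2CO3, Bu4NHSO4, MeCN/CH2(OMe)2/aq. buffer pH 10.5, 0 °C; extraction; then Bu4NF, THF, 0 → 25 °C; aq. NH4Cl
Reagents that add atoms: potassium peroxymonosulfate [K+].[O-]S(=O)(=O)OO
Why: Shi epoxidation of the (E)-disubstituted styrenyl alkene through the spiro transition state should set both epoxide centres as S,S under catalyst control (the enantiomeric ketone series gives R,R), and the phenoxide freed by fluoride then opens the epoxide 5-exo-tet at the non-benzylic carbon with inversion (giving 2R) while the benzylic C–O bond keeps its S configuration.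

Step 5
Reactants: 8 (S)-[3,4-bis(benzyloxy)phenyl][(2R)-6-(benzyloxy)-2,3-dihydro-1-benzofuran-2-yl]methanol
Product: 10 (2R,3S)-7-(benzyloxy)-2-[3,4-bis(benzyloxy)phenyl]-3,4-dihydro-2H-chromen-3-yl acetate, via tricyclic aryloxiranium ion 9 (not isolated)
Conditions: TsOH·H2O (5 mol %), AcOH (0.02 M), 40 °C
Reagents that add atoms: acetic acid CC(=O)O
Why: Protonation and loss of water from the benzylic carbinol of 8 (readily ionised because of the 3,4-bis(benzyloxy)phenyl group) proceeds with backside participation of the dihydrofuran oxygen, a 3-exo-tet closure that gives the trans-disubstituted aryloxiranium ion 9; acetic acid then opens 9 at the non-benzylic carbon (the former C2 of the dihydrobenzofuran) anti to oxygen, so the O1–C(benzylic) bond becomes the O1–C2 bond of the chroman and the five-membered ether is enlarged to the pyran ring by a 1,2-oxygen shift and not by a direct 6-endo closure. The closest known reaction types are the oxiranium-mediated enlargement of 2-(1-sulfonyloxyalkyl)tetrahydrofurans to 3-acyloxytetrahydropyrans, the aziridinium counterpart from prolinols to 3-substituted piperidines, and the reverse ring contraction of activated 2,3-trans-flavan-3-ols. C3 (S) results from inversion at the 2R ring carbon of 8 and C2 (R) from inversion at the S carbinol carbon, both under substrate control; if the benzylic cation opens, the more stable trans-oxiranium ion and the diequatorial product should restore the same 2,3-trans relationship. The step needs opening at the secondary carbon over return at the benzylic carbon: return only gives dihydrobenzofuran benzylic acetates that re-ionise under the conditions, whereas the secondary acetate 10 does not, so the material should funnel to 10. High dilution in the nucleophilic solvent is meant to suppress intermolecular Friedel–Crafts alkylation of the benzo ring and 1,2-hydride shift to the 2-benzylbenzofuran.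

Step 6
Reactants: 10 (2R,3S)-7-(benzyloxy)-2-[3,4-bis(benzyloxy)phenyl]-3,4-dihydro-2H-chromen-3-yl acetate
Product: 11 (2R,3S,4S)-7-(benzyloxy)-2-[3,4-bis(benzyloxy)phenyl]-4-(2-ethoxyethoxy)-3,4-dihydro-2H-chromen-3-yl acetate
Conditions: DDQ (2 equiv), EtOCH2CH2OH (5 equiv), CH2Cl2, 25 °C
Reagents that add atoms: 2-ethoxyethanol CCOCCO
Why: Oxidative C4 functionalisation of a benzylated flavan-3-ol, in which DDQ abstracts hydride from C4 (cation stabilised by the para 7-benzyloxy group and the ortho ring oxygen) and the alcohol traps the cation; C2 and C3 are untouched, and the C4 configuration (drawn as the quasi-axial 4β ether) is immaterial because it is erased in step 7.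

Step 7
Reactants: 11 (2R,3S,4S)-7-(benzyloxy)-2-[3,4-bis(benzyloxy)phenyl]-4-(2-ethoxyethoxy)-3,4-dihydro-2H-chromen-3-yl acetate; 10 (2R,3S)-7-(benzyloxy)-2-[3,4-bis(benzyloxy)phenyl]-3,4-dihydro-2H-chromen-3-yl acetate
Product: 12 bis(3-O-acetyl)-hexa-O-benzyl derivative of the target
Conditions: 10 (4 equiv), TMSOTf (0.2 equiv), CH2Cl2, −78 → −40 °C; Et3N
Reagents that add atoms: none
Why: Proanthocyanidin-type Friedel–Crafts coupling, in which the Lewis acid ionises the C4 ether, the 3-acetate shields the β face as a cis-fused acetoxonium ion so the arene should enter from the α face (3,4-trans), and C6 of 10 (para to O1, one flanking substituent) should react in preference to C8 (flanked by two oxygens), with excess 10 limiting chain growth.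

Step 8
Reactants: 12 bis(3-O-acetyl)-hexa-O-benzyl derivative of the target
Product: 14 (2R,3S,4R)-2-(3,4-dihydroxyphenyl)-4-[(2R,3S)-2-(3,4-dihydroxyphenyl)-3,7-dihydroxy-3,4-dihydro-2H-chromen-6-yl]-3,4-dihydro-2H-chromene-3,7-diol, via hexa-O-benzyl dimer diol 13 (not isolated)
Conditions: K2CO3 (cat.), MeOH/THF, 25 °C; AcOH to pH 7; then H2 (1 atm), Pd(OH)2/C, THF/MeOH/H2O, 25 °C
Reagents that add atoms: none
Why: Base-catalysed methanolysis of the two acetates followed by hydrogenolysis of the six aryl benzyl ethers should free the target without touching any stereocentre, since the interflavan bond and the ring C2–O1 bonds are expected to survive mild hydrogenolysis.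

Compound list
1 | 1-[4-(benzyloxy)-2-hydroxyphenyl]ethan-1-one | CC(=O)c1ccc(OCc2ccccc2)cc1O | starting material
2 | 3,4-bis(benzyloxy)benzaldehyde | O=Cc1ccc(OCc2ccccc2)c(OCc2ccccc2)c1 | starting material
3 | (2E)-1-[4-(benzyloxy)-2-hydroxyphenyl]-3-[3,4-bis(benzyloxy)phenyl]prop-2-en-1-one | O=C(/C=C/c1ccc(OCc2ccccc2)c(OCc2ccccc2)c1)c1ccc(OCc2ccccc2)cc1O | intermediate
4 | 5-(benzyloxy)-2-{(2E)-3-[3,4-bis(benzyloxy)phenyl]prop-2-enoyl}phenyl ethyl carbonate | CCOC(=O)Oc1cc(OCc2ccccc2)ccc1C(=O)/C=C/c1ccc(OCc2ccccc2)c(OCc2ccccc2)c1 | intermediate (not isolated)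
5 | 5-(benzyloxy)-2-{(2E)-3-[3,4-bis(benzyloxy)phenyl]prop-2-en-1-yl}phenol | Oc1cc(OCc2ccccc2)ccc1C/C=C/c1ccc(OCc2ccccc2)c(OCc2ccccc2)c1 | intermediate
6 | {5-(benzyloxy)-2-[(2E)-3-[3,4-bis(benzyloxy)phenyl]prop-2-en-1-yl]phenoxy}tri(propan-2-yl)silane | CC(C)[Si](Oc1cc(OCc2ccccc2)ccc1C/C=C/c1ccc(OCc2ccccc2)c(OCc2ccccc2)c1)(C(C)C)C(C)C | intermediate
7 | (2S,3S)-2-[3,4-bis(benzyloxy)phenyl]-3-{4-(benzyloxy)-2-[tri(propan-2-yl)silyloxy]benzyl}oxirane | c1ccccc1COc1ccc(cc1OCc1ccccc1)[C@@H]1O[C@H]1Cc1ccc(OCc2ccccc2)cc1O[Si](C(C)C)(C(C)C)C(C)C | intermediate (not isolated)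
8 | (S)-[3,4-bis(benzyloxy)phenyl][(2R)-6-(benzyloxy)-2,3-dihydro-1-benzofuran-2-yl]methanol | O[C@@H](c1ccc(OCc2ccccc2)c(OCc2ccccc2)c1)[C@H]1Cc2ccc(OCc3ccccc3)cc2O1 | intermediate
9 | aryloxiranium ion: oxygen of the (R)-dihydrobenzofuran bridged to the (R)-benzylic carbon (trans-disubstituted oxirane, cis-fused) | c1ccccc1COc1ccc(cc1OCc1ccccc1)[C@@H]1[C@H]2Cc3ccc(OCc4ccccc4)cc3[O+]12 | intermediate (not isolated)
10 | (2R,3S)-7-(benzyloxy)-2-[3,4-bis(benzyloxy)phenyl]-3,4-dihydro-2H-chromen-3-yl acetate (3-O-acetyl-tri-O-benzylfisetinidol) | CC(=O)O[C@H]1Cc2ccc(OCc3ccccc3)cc2O[C@@H]1c1ccc(OCc2ccccc2)c(OCc2ccccc2)c1 | intermediate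
11 | (2R,3S,4S)-7-(benzyloxy)-2-[3,4-bis(benzyloxy)phenyl]-4-(2-ethoxyethoxy)-3,4-dihydro-2H-chromen-3-yl acetate (4β ether drawn; its 4-epimer serves equally) | CC(=O)O[C@H]1[C@@H](OCCOCC)c2ccc(OCc3ccccc3)cc2O[C@@H]1c1ccc(OCc2ccccc2)c(OCc2ccccc2)c1 | intermediate
12 | bis(3-O-acetyl)-hexa-O-benzyl derivative of the target (upper unit 2R,3S,4S with 4α-aryl; lower unit 2R,3S) | C(c1ccccc1)Oc1ccc2c(c1)O[C@H](c1ccc(OCc3ccccc3)c(OCc3ccccc3)c1)[C@@H](OC(C)=O)[C@@H]2c1cc2c(cc1OCc1ccccc1)O[C@H](c1ccc(OCc3ccccc3)c(OCc3ccccc3)c1)[C@@H](OC(C)=O)C2 | intermediate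
13 | hexa-O-benzyl derivative of the target (both 3-OH free; upper unit 2R,3S,4S; lower unit 2R,3S) | C(c1ccccc1)Oc1ccc2c(c1)O[C@H](c1ccc(OCc3ccccc3)c(OCc3ccccc3)c1)[C@@H](O)[C@@H]2c1cc2c(cc1OCc1ccccc1)O[C@H](c1ccc(OCc3ccccc3)c(OCc3ccccc3)c1)[C@@H](O)C2 | intermediate (not isolated)
14 | (2R,3S,4R)-2-(3,4-dihydroxyphenyl)-4-[(2R,3S)-2-(3,4-dihydroxyphenyl)-3,7-dihydroxy-3,4-dihydro-2H-chromen-6-yl]-3,4-dihydro-2H-chromene-3,7-diol | Oc1ccc2c(c1)O[C@H](c1ccc(O)c(O)c1)[C@@H](O)[C@@H]2c1cc2c(cc1O)O[C@H](c1ccc(O)c(O)c1)[C@@H](O)C2 | target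

Total step count: 8. Longest linear sequence: 8 steps (1 → 14; compound 10 is used twice, as precursor of 11 and as the nucleophile of step 7).

Steps most likely to fail

Step 5. The benzylic cation may be lost by 1,2-hydride shift or elimination to the aromatic 2-benzylbenzofuran, or by intermolecular Friedel–Crafts self-alkylation. Acetate may also be too weak a nucleophile to open the oxiranium ion at the secondary carbon, so that the funnelling stalls or the 2,3-trans relationship erodes. The fallback sets out from 8 and keeps the five-to-six enlargement but carries it with chloride and brings in the oxygen afterwards. SOCl2 and pyridine in CH2Cl2 should give, through the same oxiranium ion and a reversible benzylic chloride, (2R,3S)-7-(benzyloxy)-2-[3,4-bis(benzyloxy)phenyl]-3-chloro-3,4-dihydro-2H-chromene F1. Anti-elimination towards C4 with KOtBu in THF gives (2S)-7-(benzyloxy)-2-[3,4-bis(benzyloxy)phenyl]-2H-chromene F2 (same C2 geometry, changed label), which is kept from light. Hydroboration–oxidation (BH3·SMe2, then NaOH/H2O2) anti to the C2 aryl group gives the 2,3-trans alcohol (2R,3S)-7-(benzyloxy)-2-[3,4-bis(benzyloxy)phenyl]-3,4-dihydro-2H-chromen-3-ol F3. Acetylation (Ac2O, pyridine) comes back to the route at 10.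

Step 6. Hydride abstraction may occur at C2–H (benzylic to the catechol ring and α to O1) instead of C4–H, or go on to over-oxidation, because the benzo ring lacks a 5-oxygen substituent. The fallback sets out from chalcone 3 and builds the C4 oxygen from the chalcone carbonyl. Protection (MOMCl, NaH, DMF) gives (2E)-1-[4-(benzyloxy)-2-(methoxymethoxy)phenyl]-3-[3,4-bis(benzyloxy)phenyl]prop-2-en-1-one F4. Juliá–Colonna epoxidation (poly-L-leucine, H2O2, NaOH, toluene/H2O) gives [4-(benzyloxy)-2-(methoxymethoxy)phenyl]{(2R,3S)-3-[3,4-bis(benzyloxy)phenyl]oxiran-2-yl}methanone F5. HCl in MeOH removes the acetal, and the phenol opens the epoxide at the benzylic carbon with inversion to give (2R,3R)-7-(benzyloxy)-2-[3,4-bis(benzyloxy)phenyl]-3-hydroxy-2,3-dihydro-4H-chromen-4-one F6. NaBH4 in MeOH gives the 3,4-trans diol (2R,3S,4R)-7-(benzyloxy)-2-[3,4-bis(benzyloxy)phenyl]-3,4-dihydro-2H-chromene-3,4-diol F7. Ac2O and pyridine give (2R,3R,4R)-7-(benzyloxy)-2-[3,4-bis(benzyloxy)phenyl]-3,4-dihydro-2H-chromene-3,4-diyl diacetate F8 (same geometry, changed C3 label). F8 takes the place of 11 and, with 10 and TMSOTf as in step 7, comes back to the route at 12.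

Step 7. The ionised electrophile may be consumed by self-condensation and chain growth, the new interflavan bond may be cleaved again by the acid, or facial selectivity at C4 may erode. The fallback sets out from 11 and replaces hard Lewis-acid ionisation of the ether by soft, thiophilic activation in an essentially neutral medium. Benzyl mercaptan with BF3·OEt2 in CH2Cl2 at −78 °C gives (2R,3R,4R)-4-(benzylsulfanyl)-7-(benzyloxy)-2-[3,4-bis(benzyloxy)phenyl]-3,4-dihydro-2H-chromen-3-yl acetate F9. AgBF4 in THF at 0 °C then releases the C4 cation in the presence of 10, and the coupling comes back to the route at 12.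

Further compounds
F1 | step 5 | (2R,3S)-7-(benzyloxy)-2-[3,4-bis(benzyloxy)phenyl]-3-chloro-3,4-dihydro-2H-chromene | Cl[C@H]1Cc2ccc(OCc3ccccc3)cc2O[C@@H]1c1ccc(OCc2ccccc2)c(OCc2ccccc2)c1
F2 | step 5 | (2S)-7-(benzyloxy)-2-[3,4-bis(benzyloxy)phenyl]-2H-chromene | C1=Cc2ccc(OCc3ccccc3)cc2O[C@@H]1c1ccc(OCc2ccccc2)c(OCc2ccccc2)c1
F3 | step 5 | (2R,3S)-7-(benzyloxy)-2-[3,4-bis(benzyloxy)phenyl]-3,4-dihydro-2H-chromen-3-ol | O[C@H]1Cc2ccc(OCc3ccccc3)cc2O[C@@H]1c1ccc(OCc2ccccc2)c(OCc2ccccc2)c1
F4 | step 6 | (2E)-1-[4-(benzyloxy)-2-(methoxymethoxy)phenyl]-3-[3,4-bis(benzyloxy)phenyl]prop-2-en-1-one | COCOc1cc(OCc2ccccc2)ccc1C(=O)/C=C/c1ccc(OCc2ccccc2)c(OCc2ccccc2)c1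
F5 | step 6 | [4-(benzyloxy)-2-(methoxymethoxy)phenyl]{(2R,3S)-3-[3,4-bis(benzyloxy)phenyl]oxiran-2-yl}methanone | COCOc1cc(OCc2ccccc2)ccc1C(=O)[C@@H]1O[C@H]1c1ccc(OCc2ccccc2)c(OCc2ccccc2)c1
F6 | step 6 | (2R,3R)-7-(benzyloxy)-2-[3,4-bis(benzyloxy)phenyl]-3-hydroxy-2,3-dihydro-4H-chromen-4-one | O[C@H]1C(=O)c2ccc(OCc3ccccc3)cc2O[C@@H]1c1ccc(OCc2ccccc2)c(OCc2ccccc2)c1
F7 | step 6 | (2R,3S,4R)-7-(benzyloxy)-2-[3,4-bis(benzyloxy)phenyl]-3,4-dihydro-2H-chromene-3,4-diol | O[C@H]1[C@H](O)c2ccc(OCc3ccccc3)cc2O[C@@H]1c1ccc(OCc2ccccc2)c(OCc2ccccc2)c1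
F8 | step 6 | (2R,3R,4R)-7-(benzyloxy)-2-[3,4-bis(benzyloxy)phenyl]-3,4-dihydro-2H-chromene-3,4-diyl diacetate | CC(=O)O[C@H]1[C@H](OC(C)=O)c2ccc(OCc3ccccc3)cc2O[C@@H]1c1ccc(OCc2ccccc2)c(OCc2ccccc2)c1
F9 | step 7 | (2R,3R,4R)-4-(benzylsulfanyl)-7-(benzyloxy)-2-[3,4-bis(benzyloxy)phenyl]-3,4-dihydro-2H-chromen-3-yl acetate | CC(=O)O[C@H]1[C@H](SCc2ccccc2)c2ccc(OCc3ccccc3)cc2O[C@@H]1c1ccc(OCc2ccccc2)c(OCc2ccccc2)c1
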